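## The problem

Target 15 is a single cyclohexene, numbered here with C1 carrying the C7H2 benzoate, C2 as the vinylic CH and C3–C6 as four contiguous carbinol carbons (3S,4S,5R,6R), of which only O5 is benzoylated. All four ring oxygens lie on one face, whereas an addition to an oxygenated cyclohexene normally goes anti to the oxygen already present. Each oxygen must therefore come either from a rigid bicyclic precursor or from a carbonyl that is reduced from the open face. C5 is the centre that can control the others: if O5 begins as an oxygen bridge, O3 and O4 can be placed exo to it and C6 can be set later by hydride entering anti to it. O5 must also be told apart from three other secondary hydroxyls, which is simplest if it is the only free ring hydroxyl when the benzoates go on. Several features are fragile: the allylic C3–O and C6–O bonds flanking C1=C2 can ionise in strong acid, the O5 benzoate sits between two cis hydroxyls and migrates under base, and any intermediate with a carbonyl at C6 or C7 has a β-oxygen and can eliminate towards an arene. The enabling feature is that C2–C3–C4–C5 with O5 map onto furan (C2 and C5 its α-carbons, O5 its oxygen) and C6–C1–C7 onto an acrylate (C1 the α-carbon, C7 the carbonyl). Their [4+2] union is a 7-oxabicyclo[2.2.1]heptene in which a C1 enolate can later break the C2–O bond, giving C1=C2 and leaving O5 as a free hydroxyl.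

## Retrosynthesis

**15 ⇒ 14.** No skeletal bond is cut; the O3 and O4 hydrogens are replaced by one isopropylidene acetal. The cis-vicinal O3/O4 pair is the natural pair for a five-membered acetal, and it comes off in aqueous acid, where benzoates migrate only slowly. The forward step must hydrolyse the acetal without touching two esters and two allylic alcohols.

**14 ⇒ 13.** The C6–H bond is cut, so the C6 carbinol becomes the ketone of enone 13. C6 is the one centre the bicycle cannot deliver. A direct hydroxylation would enter anti to the oxygens already present and give the wrong epimer, whereas a hydride entering anti to them leaves O6 cis. The forward reduction must be 1,2-selective, face-selective and non-basic.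

**13 ⇒ 12 ⇒ 11.** The C6–O bond is cut, which returns C6 to the CH2 that an acrylate β-carbon supplies. Hexavalent chromium oxidants favour the allylic site next to the less substituted alkene carbon, which here is the oxygen-bearing C3 methine. A selenium-based ene oxidation (Riley oxidation) works at the more substituted terminus, C1, and therefore at C6 or C7; C7 is deactivated by its benzoate. The oxidation is therefore planned as a selenium hydroxylation to 12 followed by oxidation to 13. Precursor 11 has three stereocentres and no oxygen at C6.

**11 ⇒ 9 + 10, and 9 ⇒ 8.** The two acyl–oxygen bonds at O5 and O7 are cut. Both benzoates come from benzoyl chloride 10, used in excess in one operation, because O5 and O7 are the only free hydroxyls of diol 9. Diol 9 is the reduction product of ester 8. Reduction must precede benzoylation because the hydride reagent would strip benzoates.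

**8 ⇒ 6 (through enolate 7).** The C2–O5 bond is re-formed, the reverse of an E1cB elimination. This is the cut that gives the route its logic: it places C1=C2 without regiochemical ambiguity and unveils O5 alone. Precursor 6 is a rigid bicycle whose faces are easy to tell apart. The forward step asks that enolate 7 expel the bridge oxygen and that the reaction stop there.

**6 ⇒ 5 ⇒ 4 ⇒ 3.** The ester is traced to the imide, the acetal to the diol, and the C3–O and C4–O bonds are cut as a syn dihydroxylation from the exo face of the bicyclic alkene. Osmylation is placed directly after the cycloaddition so that the alkene, and with it the risk of cycloreversion, is removed at once. Methanolysis is placed after it, where epimerisation at C1 is harmless because that centre is about to become trigonal.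

**3 ⇒ 1 + 2.** The C1–C2 and C5–C6 bonds are cut in a Diels–Alder sense to furan 1 and 3-acryloyl-1,3-oxazolidin-2-one 2. Both are commodity chemicals, the step closes the carbocycle and sets three stereocentres, and the two-point binding of the imide allows catalysis by [Cu((R,R)-t-Bu-box)](SbF6)2. A β-oxygenated acrylate would bring O6 with it, but furan is too poor a diene for β-substituted dienophiles, and a β-acyloxy group would be the better leaving group in the later enolate opening. The forward reaction must be enantioface-selective, endo-selective and free of cycloreversion.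

## Roads not taken

Alternative 1: The cut is at the C5–O and C6–O bonds, back to an arene. Bromobenzene A1 is oxidised by whole cells of E. coli JM109(pDTG601), whose toluene dioxygenase adds dioxygen across the future C5–C6 bond and gives the cis-diol A2. No ring closes, because the arene already is the ring, and bromine marks C1 for later attachment of C7.
- Merits: one fermentation step from a bulk arene, an enantiopure product, and O5 and O6 in the correct absolute configuration. O6 is exactly the oxygen that the chosen plan must add late by C–H oxidation, so in this respect A2 is the better starting point.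
- Weak points: O3 and O4 must be added across C3=C4 on the same face as O5/O6, but once those two are tied in a cyclic acetal OsO4 attacks the opposite face, so the all-cis array needs an indirect sequence with inversions. O5 and O6 form a cis-diol pair of which only O5 is to be benzoylated. C7 is missing and needs a Pd(PPh3)4-catalysed carbonylation and a reduction.
- Comparison: the chosen plan offsets its late C6 oxidation by delivering three oxygens all-cis from the bicycle, by having O5 unique from the start, and by carrying C7 from the first step.

Alternative 2: The cut is at C3–C4 and C5–C6. Diene A3 and vinylene carbonate A4 combine in a thermal endo Diels–Alder reaction that closes the cyclohexene and gives the meso all-cis adduct A5.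
- Merits: all four ring oxygens arrive all-cis in one step. This is better than the chosen plan, which needs three separate operations for them, and no C–H oxidation is required.
- Weak points: A5 is meso, so absolute configuration rests on a desymmetrising benzoylation that must pick an inner oxygen (O5, not O6 or O3) and one of two enantiotopic partners; no established catalyst does both on this substrate. A4 is a sluggish dienophile and the cycloaddition needs forcing conditions. C7 must be attached to a vinylic CH, which means oxidation to an enone, α-functionalisation and reduction.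
- Comparison: the chosen plan sets absolute configuration by a catalyst in the bond-forming step, has C7 built in, and differentiates O5 by construction. It pays for this with the late introduction of O6.

Alternative 3: The cut is at C2–C3. Hexenopyranoside A6 is treated with Hg(OCOCF3)2 in aqueous acetone. Oxymercuration of the enol ether opens the pyranoside, and the mercury enolate adds to the freed aldehyde, closing the carbocycle as cyclohexanone A7.
- Merits: C4, C5 and C6 come from the chiral pool with certain absolute configuration, the O5 benzoate is placed on the sugar, and O6 is present. In certainty of configuration this road is better than an asymmetric catalyst.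
- Weak points: A6 needs a long protecting-group sequence in the allo series, which is not among the cheap hexoses. Mercury is used. C3 is set by substrate control in the aldol step and is not secured for the cis arrangement. The easy elimination of A7 runs towards C2=C3 and would destroy the C3 carbinol, while the target needs C7 added at C1 and the alkene at C1=C2.
- Comparison: the chosen plan is shorter, avoids mercury and has C1=C2 and C7 placed by the bridge opening. Against the certain configuration of A7 it sets a catalyst-controlled cycloaddition whose product can be crystallised.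

Key step: step 1

Assumption: furan is taken to follow the sense of induction this catalyst family shows with cyclopentadiene, where the (S,S)-ligand leads to the 2S adduct, so the (R,R)-ligand, 2,2'-(propane-2,2-diyl)bis[(4R)-4-tert-butyl-4,5-dihydro-1,3-oxazole], is specified.

## Route

Bicyclic compounds use 7-oxabicyclo[2.2.1]heptane numbering, in which bicyclic C2, C1, C6, C5, C4, C3 become target C1, C2, C3, C4, C5, C6.

Step 1
Reactants: 1 furan; 2 3-acryloyl-1,3-oxazolidin-2-one
Product: 3 3-[(1R,2R,4R)-7-oxabicyclo[2.2.1]hept-5-ene-2-carbonyl]-1,3-oxazolidin-2-one (endo adduct)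
Conditions: [Cu((R,R)-t-Bu-box)](SbF6)2 (5 mol %, from CuCl2, ligand, AgSbF6), excess furan, CH2Cl2, −78 °C; cold filtration through silica, crystallisation
Reagents that add atoms: none
Why: The cationic divalent copper centre binds both carbonyl oxygens of 2, which holds the acrylate s-cis in a distorted square-planar chelate; one tert-butyl group of the (R,R)-ligand covers one enantioface of the alkene, and furan 1 adds to the other in a concerted, asynchronous [4+2] cycloaddition that forms C1–C2 and C5–C6. The closest known reaction type is the bis(oxazoline)–copper-catalysed Diels–Alder reaction of 3-acryloyloxazolidin-2-one with cyclic dienes, furan included. The cyclohexene ring closes by suprafacial addition across the 2,5-positions of furan, so the carbocycle and the oxygen bridge of the 7-oxabicyclo[2.2.1]heptene arise in the same event. The two bridgeheads (future C2 and C5) and C1 are tied to one another by the endo transition state and fixed in the absolute sense by the ligand, the (R,R)-ligand being chosen for the (1R,2R,4R)-adduct. The step needs enantioface selectivity, supplied by the two-point chelation of the imide, and endo selectivity, supplied by kinetic control at −78 °C. It also needs freedom from cycloreversion, so the catalyst is removed cold and 3 is crystallised, which should also remove the exo isomer; the exo adduct carries mirror-image bridgeheads and would erode enantiomeric purity once C1 becomes trigonal in step 5.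

Step 2
Reactants: 3 3-[(1R,2R,4R)-7-oxabicyclo[2.2.1]hept-5-ene-2-carbonyl]-1,3-oxazolidin-2-one
Product: 4 3-[(1S,2R,4R,5S,6R)-5,6-dihydroxy-7-oxabicyclo[2.2.1]heptane-2-carbonyl]-1,3-oxazolidin-2-one (exo,exo-diol)
Conditions: OsO4 (2 mol %), N-methylmorpholine N-oxide (1.5 equiv), acetone–H2O (8:1), 0→23 °C
Reagents that add atoms: osmium tetroxide, O=[Os](=O)(=O)=O; N-methylmorpholine N-oxide, C[N+]1([O-])CCOCC1 (terminal oxidant that restores OsO4); water, O (hydrolyses the osmate ester)
Why: Catalytic syn dihydroxylation of the strained alkene; OsO4 should add from the exo face, next to the oxygen bridge, because the endo face is covered by the C2–C3 bridge and the endo acyl group, which sets O3 and O4 cis to O5. Removing the alkene ends any cycloreversion, and the exo hydroxyls cannot reach the endo imide carbonyl.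

Step 3
Reactants: 4 3-[(1S,2R,4R,5S,6R)-5,6-dihydroxy-7-oxabicyclo[2.2.1]heptane-2-carbonyl]-1,3-oxazolidin-2-one
Product: 5 3-[(1S,2R,4R,5R,6S)-5,6-(isopropylidenedioxy)-7-oxabicyclo[2.2.1]heptane-2-carbonyl]-1,3-oxazolidin-2-one (exo acetonide)
Conditions: 2,2-dimethoxypropane, pyridinium p-toluenesulfonate (cat.), acetone, 23 °C
Reagents that add atoms: 2,2-dimethoxypropane, COC(C)(C)OC
Why: Acid-catalysed transacetalisation; the cis exo diol closes a five-membered dioxolane readily, and the imide tolerates the weak acid.

Step 4
Reactants: 5 3-[(1S,2R,4R,5R,6S)-5,6-(isopropylidenedioxy)-7-oxabicyclo[2.2.1]heptane-2-carbonyl]-1,3-oxazolidin-2-one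
Product: 6 methyl (1S,2R,4R,5R,6S)-5,6-(isopropylidenedioxy)-7-oxabicyclo[2.2.1]heptane-2-carboxylate
Conditions: MeMgBr (1.2 equiv) added to MeOH–CH2Cl2 (forms MeOMgBr), 0 °C; aq. NH4Cl
Reagents that add atoms: methanol, CO (delivered as MeOMgBr)
Why: Chelation-assisted methanolysis of the exocyclic imide carbonyl, a standard imide-to-ester exchange. Epimerisation at C1 would be harmless because that centre becomes trigonal in step 5, and any premature bridge opening gives 8 itself.

Step 5
Reactants: 6 methyl (1S,2R,4R,5R,6S)-5,6-(isopropylidenedioxy)-7-oxabicyclo[2.2.1]heptane-2-carboxylate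
Product: 8 methyl (3S,4R,5R)-5-hydroxy-3,4-(isopropylidenedioxy)cyclohex-1-ene-1-carboxylate, via lithium ester enolate 7 (not isolated)
Conditions: LiN(SiMe3)2 (1.1 equiv), THF, −78→−40 °C; aq. NH4Cl
Reagents that add atoms: none
Why: E1cB β-elimination: the C1 enolate 7 has the strained C2–O bridge bond in the β position and expels the bridging alkoxide, which gives C1=C2 in conjugation with the ester and leaves O5 as the only free hydroxyl. C3, C4 and C5 are not touched, and one equivalent of base at low temperature should prevent further elimination.

Step 6
Reactants: 8 methyl (3S,4R,5R)-5-hydroxy-3,4-(isopropylidenedioxy)cyclohex-1-ene-1-carboxylate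
Product: 9 [(3S,4R,5R)-5-hydroxy-3,4-(isopropylidenedioxy)cyclohex-1-en-1-yl]methanol
Conditions: i-Bu2AlH (3.5 equiv), CH2Cl2, −78→0 °C; aq. potassium sodium tartrate
Reagents that add atoms: none
Why: 1,2-Reduction of an α,β-unsaturated ester to the allylic alcohol by i-Bu2AlH, which does not reduce the conjugated alkene or the acetal.

Step 7
Reactants: 9 [(3S,4R,5R)-5-hydroxy-3,4-(isopropylidenedioxy)cyclohex-1-en-1-yl]methanol; 10 benzoyl chloride
Product: 11 [(3S,4R,5R)-5-(benzoyloxy)-3,4-(isopropylidenedioxy)cyclohex-1-en-1-yl]methyl benzoate
Conditions: 10 (2.5 equiv), pyridine, 4-(dimethylamino)pyridine (cat.), CH2Cl2, 0→23 °C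
Reagents that add atoms: benzoyl chloride, O=C(Cl)c1ccccc1 (the second equivalent of 10, which supplies the second benzoyl group)
Why: Nucleophile-catalysed acylation in which two equivalents of 10 are consumed, one at the primary O7 and one at the secondary O5. These are the only free hydroxyls, so the benzoate pattern of the target follows from the protecting-group pattern.

Step 8
Reactants: 11 [(3S,4R,5R)-5-(benzoyloxy)-3,4-(isopropylidenedioxy)cyclohex-1-en-1-yl]methyl benzoate
Product: 12 [(3S,4S,5R,6S)-5-(benzoyloxy)-6-hydroxy-3,4-(isopropylidenedioxy)cyclohex-1-en-1-yl]methyl benzoate (O6 trans to O5)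
Conditions: SeO2 (0.5 equiv), t-BuOOH (3 equiv), CH2Cl2, 25→40 °C
Reagents that add atoms: selenium dioxide, O=[Se]=O (delivers O6); tert-butyl hydroperoxide, CC(C)(C)OO (reoxidises the reduced selenium)
Why: Riley allylic oxidation by ene reaction and [2,3]-sigmatropic shift: selenium bonds to the less substituted alkene carbon C2 and hydrogen is taken from a carbon on C1, the ring CH2 at C6 in preference to the benzoate-deactivated C7, so C1=C2 is restored and the C3–H is never engaged. The reagent should enter anti to the acetonide and give mainly the 6S alcohol, but either epimer serves because C6 is made trigonal in step 9.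

Step 9
Reactants: 12 [(3S,4S,5R,6S)-5-(benzoyloxy)-6-hydroxy-3,4-(isopropylidenedioxy)cyclohex-1-en-1-yl]methyl benzoate
Product: 13 [(3S,4S,5S)-5-(benzoyloxy)-3,4-(isopropylidenedioxy)-6-oxocyclohex-1-en-1-yl]methyl benzoate
Conditions: Dess–Martin periodinane (1.5 equiv), NaHCO3, CH2Cl2, 0→23 °C
Reagents that add atoms: none
Why: Dess–Martin oxidation of a secondary allylic alcohol to the enone under buffered, non-basic conditions, which should spare the β-alkoxy ketone from elimination.

Step 10
Reactants: 13 [(3S,4S,5S)-5-(benzoyloxy)-3,4-(isopropylidenedioxy)-6-oxocyclohex-1-en-1-yl]methyl benzoate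
Product: 14 [(3S,4S,5R,6R)-5-(benzoyloxy)-6-hydroxy-3,4-(isopropylidenedioxy)cyclohex-1-en-1-yl]methyl benzoate
Conditions: NaBH4, CeCl3·7H2O, MeOH, −78 °C; AcOH quench
Reagents that add atoms: none
Why: Luche reduction gives 1,2-addition only; hydride should enter C6 from the face opposite the dioxolane (whose axial C4–O bond blocks the other face) and the O5 benzoate, which sets 6R with O6 cis to O5. The low temperature and acidic quench should prevent benzoyl migration in the alkoxide.

Step 11
Reactants: 14 [(3S,4S,5R,6R)-5-(benzoyloxy)-6-hydroxy-3,4-(isopropylidenedioxy)cyclohex-1-en-1-yl]methyl benzoate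
Product: 15 [(3S,4S,5R,6R)-5-(benzoyloxy)-3,4,6-trihydroxycyclohex-1-en-1-yl]methyl benzoate
Conditions: CF3CO2H–H2O (9:1), 0 °C
Reagents that add atoms: none
Why: Acid hydrolysis of the isopropylidene acetal; benzoates are stable to brief aqueous acid, and acyl migration is slow in acidic medium.

## Compound list

1 | furan | c1ccoc1 | starting material
2 | 3-acryloyl-1,3-oxazolidin-2-one | C=CC(=O)N1CCOC1=O | starting material
3 | 3-[(1R,2R,4R)-7-oxabicyclo[2.2.1]hept-5-ene-2-carbonyl]-1,3-oxazolidin-2-one | O=C(N1CCOC1=O)[C@@H]1C[C@@H]2C=C[C@H]1O2 | intermediate
4 | 3-[(1S,2R,4R,5S,6R)-5,6-dihydroxy-7-oxabicyclo[2.2.1]heptane-2-carbonyl]-1,3-oxazolidin-2-one | O=C(N1CCOC1=O)[C@@H]1C[C@@H]2[C@@H](O)[C@@H](O)[C@H]1O2 | intermediate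
5 | 3-[(1S,2R,4R,5R,6S)-5,6-(isopropylidenedioxy)-7-oxabicyclo[2.2.1]heptane-2-carbonyl]-1,3-oxazolidin-2-one | O=C(N1CCOC1=O)[C@@H]1C[C@@H]2[C@H]3OC(C)(C)O[C@H]3[C@H]1O2 | intermediate
6 | methyl (1S,2R,4R,5R,6S)-5,6-(isopropylidenedioxy)-7-oxabicyclo[2.2.1]heptane-2-carboxylate | COC(=O)[C@@H]1C[C@@H]2[C@H]3OC(C)(C)O[C@H]3[C@H]1O2 | intermediate
7 | lithium enolate of 6 (formed in the flask, not isolated) | [Li+].COC([O-])=C1C[C@@H]2[C@H]3OC(C)(C)O[C@H]3[C@H]1O2 | intermediate
8 | methyl (3S,4R,5R)-5-hydroxy-3,4-(isopropylidenedioxy)cyclohex-1-ene-1-carboxylate | COC(=O)C1=C[C@@H]2OC(C)(C)O[C@@H]2[C@H](O)C1 | intermediate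
9 | [(3S,4R,5R)-5-hydroxy-3,4-(isopropylidenedioxy)cyclohex-1-en-1-yl]methanol | OCC1=C[C@@H]2OC(C)(C)O[C@@H]2[C@H](O)C1 | intermediate
10 | benzoyl chloride | O=C(Cl)c1ccccc1 | starting material
11 | [(3S,4R,5R)-5-(benzoyloxy)-3,4-(isopropylidenedioxy)cyclohex-1-en-1-yl]methyl benzoate | O=C(OCC1=C[C@@H]2OC(C)(C)O[C@@H]2[C@H](OC(=O)c2ccccc2)C1)c1ccccc1 | intermediate
12 | [(3S,4S,5R,6S)-5-(benzoyloxy)-6-hydroxy-3,4-(isopropylidenedioxy)cyclohex-1-en-1-yl]methyl benzoate | O=C(OCC1=C[C@@H]2OC(C)(C)O[C@@H]2[C@H](OC(=O)c2ccccc2)[C@H]1O)c1ccccc1 | intermediate
13 | [(3S,4S,5S)-5-(benzoyloxy)-3,4-(isopropylidenedioxy)-6-oxocyclohex-1-en-1-yl]methyl benzoate | O=C(OCC1=C[C@@H]2OC(C)(C)O[C@@H]2[C@H](OC(=O)c2ccccc2)C1=O)c1ccccc1 | intermediate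
14 | [(3S,4S,5R,6R)-5-(benzoyloxy)-6-hydroxy-3,4-(isopropylidenedioxy)cyclohex-1-en-1-yl]methyl benzoate | O=C(OCC1=C[C@@H]2OC(C)(C)O[C@@H]2[C@H](OC(=O)c2ccccc2)[C@@H]1O)c1ccccc1 | intermediate
15 | [(3S,4S,5R,6R)-5-(benzoyloxy)-3,4,6-trihydroxycyclohex-1-en-1-yl]methyl benzoate | O=C(OCC1=C[C@H](O)[C@H](O)[C@H](OC(=O)c2ccccc2)[C@@H]1O)c1ccccc1 | target

## Step count and least certain steps

Total: 11 steps. Longest linear sequence: 11 steps, from 1 and 2 to 15.

**Step 1 (key step).** Incomplete endo selectivity and cycloreversion on warming are the likely failures. Both erode enantiomeric purity, because the exo adduct leads into the mirror-image series after step 5. Slow conversion of the poorly reactive furan and catalyst deactivation by moisture are further risks. Fallback: asymmetric catalysis is replaced by resolution of a crystalline acid, setting out from furan 1 and rejoining the route at 6. Furan 1 and acrylic acid, kept neat at ambient temperature with a trace of hydroquinone, should slowly deposit the endo acid as the racemate. Crystallisation of its salt with one enantiomer of 1-phenylethylamine (whichever gives the less soluble salt of the wanted acid), followed by acidification, gives (1R,2R,4R)-7-oxabicyclo[2.2.1]hept-5-ene-2-carboxylic acid F1. Esterification with (trimethylsilyl)diazomethane in methanol gives the methyl ester F2, catalytic osmylation as in step 2 gives the exo diol ester F3, and acetal formation as in step 3 returns to 6.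

**Step 8.** The ene reaction may be slow on an alkene that carries two allylic oxygens, hydrogen abstraction may occur at C7 instead of C6, and the oxidation may run on past the alcohol. Fallback: 11 is oxidised directly to enone 13 with CrO3·3,5-dimethylpyrazole in CH2Cl2 at −20 °C. This works by hydrogen abstraction and an allyl chromate, not by an ene reaction. The usual chromium site, next to C2, is here the oxygenated C3 methine, so C6 is the only allylic methylene not bonded to oxygen. The fallback sets out from 11, returns at 13 and omits 12.

**Step 10.** Poor facial selectivity is the likely failure: attack on the acetonide face would give the 6S epimer. Benzoyl migration from O5 to O6 in the alkoxide is the second risk. Fallback: substrate control is replaced by reagent control. Enone 13 is reduced with catecholborane and (R)-2-methyl-CBS-oxazaborolidine, that is (3aR)-1-methyl-3,3-diphenyltetrahydro-1H,3H-pyrrolo[1,2-c][1,3,2]oxazaborole, in toluene at −78 °C (Corey–Bakshi–Shibata reduction). The trisubstituted alkenyl arm at C1 is taken as the large group, which directs hydride to the face anti to O5. This sets out from 13 and returns at 14 without a borohydride alkoxide.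

**Step 5.** Over-elimination is the likely failure: deprotonation of the product at C3 would expel the C4 oxygen and lead on to an arene. Re-closure of the bridge by oxa-Michael addition on warming is the second risk. Fallback: the opening is moved to the aldehyde oxidation level, where a mild amine base suffices; it sets out from 6 and rejoins the route at 9. Ester 6 is reduced with one equivalent of i-Bu2AlH in toluene at −78 °C to the bridged aldehyde (1S,2R,4R,5R,6S)-5,6-(isopropylidenedioxy)-7-oxabicyclo[2.2.1]heptane-2-carbaldehyde F4. 1,8-Diazabicyclo[5.4.0]undec-7-ene in CH2Cl2 at 0 °C opens it to the enal (3S,4R,5R)-5-hydroxy-3,4-(isopropylidenedioxy)cyclohex-1-ene-1-carbaldehyde F5. NaBH4 with CeCl3·7H2O in MeOH reduces this enal to diol 9.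

## Further compounds

F1 | step 1 | (1R,2R,4R)-7-oxabicyclo[2.2.1]hept-5-ene-2-carboxylic acid | OC(=O)[C@@H]1C[C@@H]2C=C[C@H]1O2
F2 | step 1 | methyl (1R,2R,4R)-7-oxabicyclo[2.2.1]hept-5-ene-2-carboxylate | COC(=O)[C@@H]1C[C@@H]2C=C[C@H]1O2
F3 | step 1 | methyl (1S,2R,4R,5S,6R)-5,6-dihydroxy-7-oxabicyclo[2.2.1]heptane-2-carboxylate | COC(=O)[C@@H]1C[C@@H]2[C@@H](O)[C@@H](O)[C@H]1O2
F0 | step 8 | none | none
F0 | step 10 | none | none
F4 | step 5 | (1S,2R,4R,5R,6S)-5,6-(isopropylidenedioxy)-7-oxabicyclo[2.2.1]heptane-2-carbaldehyde | O=C[C@@H]1C[C@@H]2[C@H]3OC(C)(C)O[C@H]3[C@H]1O2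
F5 | step 5 | (3S,4R,5R)-5-hydroxy-3,4-(isopropylidenedioxy)cyclohex-1-ene-1-carbaldehyde | O=CC1=C[C@@H]2OC(C)(C)O[C@@H]2[C@H](O)C1
A1 | alternative 1 | bromobenzene | Brc1ccccc1
A2 | alternative 1 | (1S,2S)-3-bromocyclohexa-3,5-diene-1,2-diol | BrC1=CC=C[C@H](O)[C@@H]1O
A3 | alternative 2 | (1E,3E)-1,4-diacetoxybuta-1,3-diene | CC(=O)O/C=C/C=C/OC(C)=O
A4 | alternative 2 | vinylene carbonate | O=C1OC=CO1
A5 | alternative 2 | meso all-cis 3,6-diacetoxycyclohex-1-ene-4,5-diyl carbonate | C1=C[C@H](OC(C)=O)[C@@H]2OC(=O)O[C@@H]2[C@@H]1OC(C)=O
A6 | alternative 3 | methyl 3-O-benzoyl-6-deoxy-2,4-bis-O-(triethylsilyl)-α-D-ribo-hex-5-enopyranoside (allo series) | C=C1O[C@H](OC)[C@H](O[Si](CC)(CC)CC)[C@H](OC(=O)c2ccccc2)[C@@H]1O[Si](CC)(CC)CC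
A7 | alternative 3 | 5-benzoyloxy-3-hydroxy-4,6-bis(triethylsilyloxy)cyclohexanone (target numbering, C1 carbonyl) | O=C1C[C@H](O)[C@H](O[Si](CC)(CC)CC)[C@H](OC(=O)c2ccccc2)[C@@H]1O[Si](CC)(CC)CC
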